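**Plan**

1. Retrosynthesis: the C5 O–CH3 bond is cut last, the two diketone carbonyls are traced back to a diarylalkyne, and the alkyne–C6 bond to a Sonogashira coupling with 4-ethynylanisole.
2. Ring B is then opened at O1–C2 and both C2–CH3 bonds are cut. C2 is a quaternary carbon carrying O1 and two methyl groups, which is the oxidation level of a lactone carbonyl, and C3=C4 is a ring-held cis alkene, so ring B is a coumarin lactone that has taken up two methyl groups.
3. The coumarin is cut at C3=C4 (Wittig) and at the lactone C–O bond to a salicylaldehyde, which comes from 2,5-dimethoxybenzaldehyde by Baeyer–Villiger oxidation, ortho-formylation and bromination.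
4. Forward: ring A is bought; the lactone ring closes in step 4; the anisyl ring is joined through the alkyne in step 5; the lactone is opened by double methyl addition in step 6 and reclosed as the pyran in step 7; alkyne oxidation and C5 demethylation finish the route.
5. Stereochemistry: the target has no stereocentre; the only stereochemical element on the way, the Z alkene of the ring-opened diol, is inherited from the endocyclic C3=C4 bond of the coumarin.

Key step: step 6

Remark: chromene numbering (O1, C2 to C8a) is used for the bicyclic core throughout; the target is taken as the achiral benzil 1-(5-hydroxy-8-methoxy-2,2-dimethyl-2H-chromen-6-yl)-2-(4-methoxyphenyl)ethane-1,2-dione.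

**Route**

Step 1
Reactants: 1 2,5-dimethoxybenzaldehyde
Product: 3 2,5-dimethoxyphenol, via 2,5-dimethoxyphenyl formate 2 (not isolated)
Conditions: mCPBA, CH2Cl2, 0 °C to rt; then K2CO3 (cat.), MeOH, rt
Reagents that add atoms: mCPBA (3-chloroperoxybenzoic acid), O=C(OO)c1cccc(Cl)c1
Why: Baeyer–Villiger (Dakin-type) oxidation, in which the electron-rich ortho-alkoxy aryl group migrates in preference to hydride in the Criegee intermediate, followed by methanolysis of the aryl formate in the same flask.

Step 2
Reactants: 3 2,5-dimethoxyphenol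
Product: 5 2-hydroxy-3,6-dimethoxybenzaldehyde, via salicyl alcohol magnesium phenoxide 4 (not isolated)
Conditions: MgCl2, Et3N, (CH2O)n, MeCN, reflux; aq. HCl work-up
Reagents that add atoms: paraformaldehyde (as formaldehyde), C=O
Why: Magnesium-mediated ortho-formylation (Casnati–Skattebøl reaction), in which the magnesium phenoxide delivers formaldehyde to the only free ortho position and a second formaldehyde oxidises the benzylic alkoxide by hydride transfer.

Step 3
Reactants: 5 2-hydroxy-3,6-dimethoxybenzaldehyde
Product: 6 5-bromo-2-hydroxy-3,6-dimethoxybenzaldehyde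
Conditions: NBS, MeCN, 0 °C to rt
Reagents that add atoms: N-bromosuccinimide, O=C1CCC(=O)N1Br
Why: Electrophilic aromatic bromination, expected at C5 because that position is para to the free hydroxyl, ortho to a methoxy group and meta to the formyl group, whereas C4 is para to the formyl group.

Step 4
Reactants: 6 5-bromo-2-hydroxy-3,6-dimethoxybenzaldehyde; 7 ethyl (triphenylphosphoranylidene)acetate
Product: 10 6-bromo-5,8-dimethoxy-2H-chromen-2-one, via E-acrylate ester 8 (not isolated), via Z-acrylate ester 9 (not isolated)
Conditions: PhNEt2, reflux (ca. 215 °C)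
Reagents that add atoms: ethyl (triphenylphosphoranylidene)acetate 7, CCOC(=O)C=P(c1ccccc1)(c1ccccc1)c1ccccc1
Why: Wittig olefination followed by thermal E/Z equilibration and lactonisation (the classical salicylaldehyde-to-coumarin procedure in boiling N,N-diethylaniline), in which only the Z ester can close and so drains the mixture to the coumarin.

Step 5
Reactants: 10 6-bromo-5,8-dimethoxy-2H-chromen-2-one; 11 4-ethynylanisole
Product: 12 5,8-dimethoxy-6-[(4-methoxyphenyl)ethynyl]-2H-chromen-2-one
Conditions: Pd(PPh3)2Cl2 (cat.), CuI (cat.), Et3N, DMF, 80 °C, degassed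
Reagents that add atoms: 4-ethynylanisole 11, C#Cc1ccc(OC)cc1
Why: Sonogashira coupling (oxidative addition of the aryl bromide to zerovalent palladium, transmetalation from the copper acetylide, reductive elimination), with a tertiary amine base that leaves the lactone intact.

Step 6
Reactants: 12 5,8-dimethoxy-6-[(4-methoxyphenyl)ethynyl]-2H-chromen-2-one; 13 methyllithium
Product: 15 (Z)-4-{2-hydroxy-3,6-dimethoxy-5-[(4-methoxyphenyl)ethynyl]phenyl}-2-methylbut-3-en-2-ol, via ring-opened Z-enone lithium phenoxide 14 (not isolated)
Conditions: MeLi (3.5 equiv), THF, −78 °C to 0 °C; then sat. aq. NH4Cl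
Reagents that add atoms: methyllithium 13, [Li]C
Why: Methyllithium adds to the lactone carbonyl (C2) of 12 and the tetrahedral alkoxide collapses by expelling the aryl oxide, which gives the lithium phenoxide of the (Z)-aryl butenone 14; a second methyllithium adds 1,2 to that ketone, so both C2–CH3 bonds are made in one flask and protonation should deliver 15. The closest known reaction is the classical double addition of methyllithium or methylmagnesium halides to coumarins, the standard entry to 2,2-dimethyl-2H-chromenes. No ring closes here (the lactone is opened and the pyran closes only in step 7) and no stereocentre is formed; the Z geometry of C3=C4 is carried over unchanged from the endocyclic double bond of the coumarin. The step needs 1,2- rather than 1,4-addition, addition rather than enolisation of the methyl ketone, and an untouched alkyne. The hard, unhindered organolithium at low temperature attacks carbonyl carbon, the conjugated phenoxide of 14 lowers the electrophilicity of the β-carbon, the excess of reagent compensates for any enolisation, and an internal diarylalkyne is not carbolithiated under these conditions. The alkyne at C6 is carried as a masked 1,2-diketone precisely because the organolithium cannot attack it.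

Step 7
Reactants: 15 (Z)-4-{2-hydroxy-3,6-dimethoxy-5-[(4-methoxyphenyl)ethynyl]phenyl}-2-methylbut-3-en-2-ol
Product: 16 5,8-dimethoxy-6-[(4-methoxyphenyl)ethynyl]-2,2-dimethyl-2H-chromene
Conditions: PPTS (cat.), toluene, 60 °C
Reagents that add atoms: none
Why: Acid-catalysed cyclodehydration, in which ionisation of the tertiary allylic alcohol gives a stabilised allyl cation that the neighbouring phenol, held in reach by the Z alkene, captures at the tertiary carbon to close the pyran ring under conditions too mild to touch the alkyne or the methyl ethers.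

Step 8
Reactants: 16 5,8-dimethoxy-6-[(4-methoxyphenyl)ethynyl]-2,2-dimethyl-2H-chromene
Product: 17 1-(5,8-dimethoxy-2,2-dimethyl-2H-chromen-6-yl)-2-(4-methoxyphenyl)ethane-1,2-dione
Conditions: Ph3PAuNTf2 (5 mol %), 2,6-dichloropyridine N-oxide (2.5 equiv), ClCH2CH2Cl, 60 °C
Reagents that add atoms: 2,6-dichloropyridine N-oxide, [O-][n+]1c(Cl)cccc1Cl
Why: Gold-catalysed double oxygen transfer to an alkyne, a known route from diarylalkynes to benzils: the N-oxide attacks the gold-bound alkyne, N–O cleavage gives an α-oxo gold carbene and a second N-oxide oxidises it to the diketone, so the regiochemistry of the first attack is irrelevant and the chromene alkene should be left alone.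

Step 9
Reactants: 17 1-(5,8-dimethoxy-2,2-dimethyl-2H-chromen-6-yl)-2-(4-methoxyphenyl)ethane-1,2-dione
Product: 19 dielsianone (1-(5-hydroxy-8-methoxy-2,2-dimethyl-2H-chromen-6-yl)-2-(4-methoxyphenyl)ethane-1,2-dione), via aryloxydichloroborane chelate 18 (not isolated)
Conditions: BCl3 (2 equiv), CH2Cl2, −78 °C to −20 °C; then H2O
Reagents that add atoms: none
Why: Chelation-controlled ether cleavage, in which BCl3 bridges the C6 ketone oxygen and the ortho C5 methoxy oxygen in a six-membered chelate and chloride removes that methyl group alone, the C8 and anisyl methoxy groups having no carbonyl neighbour and the low temperature sparing the chromene.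

**Compound list**

1 | 2,5-dimethoxybenzaldehyde | COc1ccc(OC)c(C=O)c1 | starting material
2 | 2,5-dimethoxyphenyl formate | COc1ccc(OC)c(OC=O)c1 | intermediate (not isolated)
3 | 2,5-dimethoxyphenol | COc1ccc(OC)c(O)c1 | intermediate
4 | 2-(hydroxymethyl)-3,6-dimethoxyphenol, held in the flask as its magnesium phenoxide | COc1ccc(OC)c(CO)c1O | intermediate (not isolated)
5 | 2-hydroxy-3,6-dimethoxybenzaldehyde | COc1ccc(OC)c(C=O)c1O | intermediate
6 | 5-bromo-2-hydroxy-3,6-dimethoxybenzaldehyde | COc1cc(Br)c(OC)c(C=O)c1O | intermediate
7 | ethyl (triphenylphosphoranylidene)acetate | CCOC(=O)C=P(c1ccccc1)(c1ccccc1)c1ccccc1 | starting material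
8 | ethyl (E)-3-(5-bromo-2-hydroxy-3,6-dimethoxyphenyl)prop-2-enoate | CCOC(=O)/C=C/c1c(O)c(OC)cc(Br)c1OC | intermediate (not isolated)
9 | ethyl (Z)-3-(5-bromo-2-hydroxy-3,6-dimethoxyphenyl)prop-2-enoate | CCOC(=O)/C=C\c1c(O)c(OC)cc(Br)c1OC | intermediate (not isolated)
10 | 6-bromo-5,8-dimethoxy-2H-chromen-2-one | COc1cc(Br)c(OC)c2ccc(=O)oc12 | intermediate
11 | 4-ethynylanisole (1-ethynyl-4-methoxybenzene) | C#Cc1ccc(OC)cc1 | starting material
12 | 5,8-dimethoxy-6-[(4-methoxyphenyl)ethynyl]-2H-chromen-2-one | COc1ccc(C#Cc2cc(OC)c3oc(=O)ccc3c2OC)cc1 | intermediate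
13 | methyllithium | [Li]C | starting material
14 | lithium phenoxide of (Z)-4-{2-hydroxy-3,6-dimethoxy-5-[(4-methoxyphenyl)ethynyl]phenyl}but-3-en-2-one | COc1ccc(C#Cc2cc(OC)c([O-])c(/C=C\C(C)=O)c2OC)cc1.[Li+] | intermediate (not isolated)
15 | (Z)-4-{2-hydroxy-3,6-dimethoxy-5-[(4-methoxyphenyl)ethynyl]phenyl}-2-methylbut-3-en-2-ol | COc1ccc(C#Cc2cc(OC)c(O)c(/C=C\C(C)(C)O)c2OC)cc1 | intermediate
16 | 5,8-dimethoxy-6-[(4-methoxyphenyl)ethynyl]-2,2-dimethyl-2H-chromene | COc1ccc(C#Cc2cc(OC)c3c(c2OC)C=CC(C)(C)O3)cc1 | intermediate
17 | 1-(5,8-dimethoxy-2,2-dimethyl-2H-chromen-6-yl)-2-(4-methoxyphenyl)ethane-1,2-dione | COc1ccc(C(=O)C(=O)c2cc(OC)c3c(c2OC)C=CC(C)(C)O3)cc1 | intermediate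
18 | dichloro{[8-methoxy-6-[(4-methoxyphenyl)(oxo)acetyl]-2,2-dimethyl-2H-chromen-5-yl]oxy}borane (chelated to the C6 ketone) | COc1ccc(C(=O)C(=O)c2cc(OC)c3c(c2OB(Cl)Cl)C=CC(C)(C)O3)cc1 | intermediate (not isolated)
19 | dielsianone, 1-(5-hydroxy-8-methoxy-2,2-dimethyl-2H-chromen-6-yl)-2-(4-methoxyphenyl)ethane-1,2-dione | COc1ccc(C(=O)C(=O)c2cc(OC)c3c(c2O)C=CC(C)(C)O3)cc1 | target

**Step count**

Total: 9 steps. Longest linear sequence: 9 steps, from 2,5-dimethoxybenzaldehyde 1.

**Steps most likely to fail**

Step 8 (gold-mediated alkyne oxidation). Oxygen transfer from the N-oxide may stall at the hindered, electron-rich diarylalkyne, or the electrophilic α-oxo gold carbene may be intercepted by the chromene double bond before the second oxidant arrives. The fallback sets out from 16 and comes back at 17 by passing through the ketone oxidation level, so that no carbene is formed. Gold-catalysed hydration of the alkyne (Ph3PAuNTf2 cat., H2O, 1,4-dioxane, 80 °C; vinylgold formation and protodeauration) should give the deoxybenzoin 1-(5,8-dimethoxy-2,2-dimethyl-2H-chromen-6-yl)-2-(4-methoxyphenyl)ethan-1-one F1, expected to predominate because oxygen adds next to the more electron-rich aryl ring, along with the regioisomer 2-(5,8-dimethoxy-2,2-dimethyl-2H-chromen-6-yl)-1-(4-methoxyphenyl)ethan-1-one F2. The two need not be separated, since Riley oxidation (SeO2, dioxane/H2O, 90 °C) of the activated methylene of either should converge on 17. The chromene has no allylic C–H bond for SeO2 to attack.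

Step 6 (double methyl addition). Enolisation of the ring-opened methyl ketone by the organolithium, or conjugate addition at C4, may outrun the second carbonyl addition and leave mono-adducts. The fallback sets out from 3 and comes back at 16, building ring B by an aryl propargyl ether Claisen rearrangement instead. Bromination of 3 para to the hydroxyl (NBS, MeCN, 0 °C) should give 4-bromo-2,5-dimethoxyphenol F3. O-Alkylation with 3-chloro-3-methylbut-1-yne (DBU, CuCl2 cat., MeCN, 0 °C) should give 1-bromo-2,5-dimethoxy-4-[(2-methylbut-3-yn-2-yl)oxy]benzene F4. Heating in N,N-diethylaniline (about 190 °C) should effect Claisen rearrangement to the only free ortho position, enolisation, 1,5-hydrogen shift and oxa-6π electrocyclisation to 6-bromo-5,8-dimethoxy-2,2-dimethyl-2H-chromene F5. Sonogashira coupling of that bromide with 11 (Pd(PPh3)2Cl2, CuI, Et3N, DMF, 80 °C) then rejoins the route at 16.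

Step 9 (selective demethylation). The Lewis acid may attack the acid-labile 2,2-dimethylchromene, or cleavage may spread to a second methyl ether. The fallback sets out from 17 and comes back at 19 by an oxidative–reductive sequence that needs no strong Lewis acid. Oxidative demethylation of the para-dimethoxyarene ((NH4)2Ce(NO3)6, MeCN/H2O, 0 °C) should give the quinone 6-[(4-methoxyphenyl)(oxo)acetyl]-2,2-dimethyl-2H-chromene-5,8-dione F6. Immediate reduction (Na2S2O4, EtOAc/H2O) should give the hydroquinone 1-(5,8-dihydroxy-2,2-dimethyl-2H-chromen-6-yl)-2-(4-methoxyphenyl)ethane-1,2-dione F7. Its C5 hydroxyl is tied up in a hydrogen bond to the C6 ketone, so methylation with MeI (1 equiv) and K2CO3 in acetone should take place at the free C8 hydroxyl only and give 19.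

Further compounds
F1 | step 8 | 1-(5,8-dimethoxy-2,2-dimethyl-2H-chromen-6-yl)-2-(4-methoxyphenyl)ethan-1-one | COc1ccc(CC(=O)c2cc(OC)c3c(c2OC)C=CC(C)(C)O3)cc1
F2 | step 8 | 2-(5,8-dimethoxy-2,2-dimethyl-2H-chromen-6-yl)-1-(4-methoxyphenyl)ethan-1-one | COc1ccc(C(=O)Cc2cc(OC)c3c(c2OC)C=CC(C)(C)O3)cc1
F3 | step 6 | 4-bromo-2,5-dimethoxyphenol | COc1cc(O)c(OC)cc1Br
F4 | step 6 | 1-bromo-2,5-dimethoxy-4-[(2-methylbut-3-yn-2-yl)oxy]benzene | COc1cc(OC(C)(C)C#C)c(OC)cc1Br
F5 | step 6 | 6-bromo-5,8-dimethoxy-2,2-dimethyl-2H-chromene | COc1cc(Br)c(OC)c2c1OC(C)(C)C=C2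
F6 | step 9 | 6-[(4-methoxyphenyl)(oxo)acetyl]-2,2-dimethyl-2H-chromene-5,8-dione | COc1ccc(C(=O)C(=O)C2=CC(=O)C3=C(C2=O)C=CC(C)(C)O3)cc1
F7 | step 9 | 1-(5,8-dihydroxy-2,2-dimethyl-2H-chromen-6-yl)-2-(4-methoxyphenyl)ethane-1,2-dione | COc1ccc(C(=O)C(=O)c2cc(O)c3c(c2O)C=CC(C)(C)O3)cc1
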